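**Retrosynthetic overview**

1. Locants: oxane O1–C2(CH3)2–C3HBr–C4–C5–C6(CH3); cyclohexane C1' (on C6), C3' (CHBr), C4' (CClCH3). The enabling feature is the O1–C2(CH3)2–C3HBr triad: a ring oxygen on a tertiary carbon next to a secondary C–Br is what bromide leaves when it opens a 1-oxoniabicyclo[3.1.0]hexane. The oxane is therefore disconnected to an oxolane (O1, C3, C4, C5, C6) that carries C2 outside the ring as C(CH3)2OH, with the ring oxygen β to that carbinol carbon.
2. The trans-diequatorial C3'-Br/C4'-Cl pair is disconnected to the cis-epoxide of the chiral-pool terpene (+)-cis-limonene 1,2-oxide, which also supplies C1', the carbocycle, C6 and its methyl. Bromide opens the epoxide at C4' in the same operation as the ring expansion, and a 1,2-bromine shift with chloride capture finishes the pair. Direct BrCl addition to the cyclohexene would favour the trans-diaxial isomer instead.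
3. C6 is set by catalytic asymmetric allylation of the methyl ketone from ozonolysis; the chain is completed by B-alkyl Suzuki coupling and alkene isomerisation; the oxolane C–O centre comes from Shi epoxidation and 5-exo opening.
4. Ring order: cyclohexane (bought), oxolane (step 6), oxane by one-carbon ring expansion of the oxolane (step 7).

Key step: step 7

Remark: iPr-DuPHOS is taken as the enantiomer that directs allyl to the Re face of ketone 3.
Remark: 1 is sold as the single cis isomer; it can also be freed from the cheaper cis/trans mixture, because only the trans isomer is opened by secondary amines.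

**Route**

Step 1
Reactants: 1 (+)-cis-limonene 1,2-oxide
Product: 3 1-[(1S,3R,6R)-6-methyl-7-oxabicyclo[4.1.0]heptan-3-yl]ethan-1-one, via ozonide 2 (not isolated)
Conditions: O3, CH2Cl2, −78 °C; then Me2S, −78 → 23 °C
Reagents that add atoms: ozone, [O-][O+]=O
Why: Ozonolysis of the 1,1-disubstituted alkene with reductive work-up should give the methyl ketone; the trisubstituted epoxide is inert to ozone and no stereocentre is touched.

Step 2
Reactants: 3 epoxy ketone; 4 allylboronic acid pinacol ester
Product: 6 (2R)-2-[(1S,3R,6R)-6-methyl-7-oxabicyclo[4.1.0]heptan-3-yl]pent-4-en-2-ol, via borate ester 5 (not isolated)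
Conditions: CuF2·2H2O (3 mol %), the appropriate enantiomer of iPr-DuPHOS (6 mol %), La(OiPr)3 (4.5 mol %), DMF, −40 °C; aq. NH4Cl
Reagents that add atoms: none
Why: Copper-catalysed enantioselective allylboration of a ketone should add allyl to the Re face under ligand control and so set C6 as (R); the catalyst has to tell CH3 from the branched ring carbon, and the remote ring stereocentres exert no bias of their own.

Step 3
Reactants: 6 homoallylic alcohol; 7 2-bromopropene
Product: 9 (2R)-6-methyl-2-[(1S,3R,6R)-6-methyl-7-oxabicyclo[4.1.0]heptan-3-yl]hept-6-en-2-ol, via B-alkyl-9-BBN adduct 8 (not isolated)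
Conditions: 9-BBN (1.5 equiv), THF, 0 → 23 °C; then 7, PdCl2(dppf) (5 mol %), 3 M aq. NaOH, THF, 50 °C
Reagents that add atoms: none
Why: Anti-Markovnikov hydroboration of the terminal alkene followed by B-alkyl Suzuki–Miyaura coupling with the vinyl bromide should join C3 to C2 under basic conditions that the epoxide and the tertiary alcohol tolerate; no stereocentre is formed.

Step 4
Reactants: 9 1,1-disubstituted alkene
Product: 10 (2R)-6-methyl-2-[(1S,3R,6R)-6-methyl-7-oxabicyclo[4.1.0]heptan-3-yl]hept-5-en-2-ol
Conditions: Co(salen)Cl (2 mol %), PhSiH3 (4 mol %), benzene, 23 °C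
Reagents that add atoms: none
Why: Cobalt-hydride (hydrogen-atom-transfer) alkene isomerisation moves a 1,1-disubstituted double bond by one position into the more stable trisubstituted isopropylidene position and should leave epoxide and alcohol untouched; no stereocentre is formed.

Step 5
Reactants: 10 epoxy alkenol
Product: 11 (2R)-4-[(2S)-3,3-dimethyloxiran-2-yl]-2-[(1S,3R,6R)-6-methyl-7-oxabicyclo[4.1.0]heptan-3-yl]butan-2-ol
Conditions: ent-Shi ketone (L-fructose-derived, 30 mol %), Oxone, K2CO3, n-Bu4NHSO4, MeCN–DMM / aq. borate buffer (pH 10.5), 0 °C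
Reagents that add atoms: Oxone (potassium peroxymonosulfate), [K+].[O-]S(=O)(=O)OO
Why: Shi epoxidation (dioxirane, spiro transition state) of the only alkene should give the (S)-epoxide with the L-ketone, since the D-ketone gives the (R)-epoxides of R–CH=C(CH3)2 olefins; the basic medium spares the acid-labile ring epoxide and the catalyst, not the remote C6, controls the new centre.

Step 6
Reactants: 11 bis-epoxy alcohol
Product: 12 2-[(2R,5R)-5-methyl-5-[(1S,3R,6R)-6-methyl-7-oxabicyclo[4.1.0]heptan-3-yl]oxolan-2-yl]propan-2-ol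
Conditions: KOt-Bu (20 mol %), THF, 0 → 23 °C
Reagents that add atoms: none
Why: Base-mediated 5-exo-tet epoxide opening (Baldwin-favoured) by the C6 alkoxide at the secondary epoxide carbon with inversion should close the oxolane and set its C2 as (R); base instead of acid keeps the attack at the less substituted carbon and should leave the cis ring epoxide, which would cyclise onto the free C6 hydroxyl under acid, intact.

Step 7
Reactants: 12 oxolane carbinol
Product: 17 (1S,2S,5R)-2-bromo-5-[(2R,5S)-5-bromo-2,6,6-trimethyloxan-2-yl]-2-methylcyclohexan-1-ol, via bromo silyl ether 13 (not isolated), via oxonium bromide 14 (not isolated), via tertiary bromide 15 (not isolated), via silyl ether 16 (not isolated)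
Conditions: TMSBr (2.5 equiv), CH2Cl2, −78 °C; then ZnBr2 (20 mol %), −20 → 23 °C; aq. citric acid/THF work-up
Reagents that add atoms: bromotrimethylsilane, C[Si](C)(C)Br
Why: Proposed new method: TMSBr first opens the cis-epoxide by trans-diaxial (Fürst–Plattner) attack of bromide at the tertiary carbon C4' and caps the C3' oxygen as TMS ether (13), then the tertiary carbinol is ionised (HBr formed in situ, ZnBr2) with anchimeric help of the oxolane oxygen, which attacks C2 and closes the three-membered ring of the 1-oxoniabicyclo[3.1.0]hexane 14 (3-exo-tet), and bromide opens the C3–O bond of 14 from the backside so that the five-membered ring becomes the six-membered oxane (endo opening, oxygen shifts from C3 to C2). The closest known reaction type is the rearrangement–ring expansion of 2-(1-sulfonyloxyalkyl)oxolanes to 3-acyloxyoxanes through the same bicyclic oxonium ions with zinc acetate, together with the Markovnikov opening of trisubstituted epoxides by halosilanes; new are the tertiary carbinol as the ionising group and bromide as the terminating nucleophile. C3 is set by SN2 inversion at the former oxolane C2, whose configuration came from the Shi epoxide, and the tertiary C4'–Br centre by inversion at the epoxide carbon; C6, C1' and C3' are not touched. The step needs opening of 14 at C3 and not at C2: capture at the tertiary C2 gives bromide 15, which ZnBr2 re-ionises to 14, while the secondary bromide in the strain-free oxane with its new tertiary C–O bond should not return under these conditions and should collect the material. It needs the C3' oxygen to stay, which the TMS ether secures (a free trans-diaxial bromohydrin would ionise with bromine participation), and the tertiary ethers to survive, which low temperature and the limited excess of TMSBr should secure. The acidic work-up removes the TMS group from 16.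

Step 8
Reactants: 17 dibromo alcohol
Product: 20 deoxycaespitol, (3S,6R)-3-bromo-6-[(1R,3R,4R)-3-bromo-4-chloro-4-methylcyclohexyl]-2,2,6-trimethyloxane, via triflate 18 (not isolated), via bromonium triflate 19 (not isolated)
Conditions: Tf2O (1.3 equiv), 2,6-di-tert-butyl-4-methylpyridine (2 equiv), CH2Cl2, −78 °C; then n-Bu4NCl (5 equiv), −78 → −20 °C
Reagents that add atoms: tetrabutylammonium chloride, CCCC[N+](CCCC)(CCCC)CCCC.[Cl-]
Why: Proposed new method: the axial triflate 18 is anti-periplanar to the axial tertiary C4'–Br bond, so bromine displaces triflate from the β face and gives the bromonium ion 19 (1,2-bromine shift, inversion at C3'); chloride then opens 19 at the tertiary carbon C4', which carries most of the positive charge (Markovnikov), from the α face (inversion at C4'), and this leaves Br on C3' and Cl on C4' trans and both equatorial, the arrangement that direct BrCl addition to the alkene does not favour; the closest known reaction type is substitution of β-bromo alcohol derivatives with neighbouring-bromine participation through a bromonium ion and the Markovnikov halide opening of bromonium ions of 1-methylcyclohexenes, and the selectivity that is needed (C4' over the trans-diaxial return of chloride to C3') rests on the tertiary cation character and on the excess of free chloride.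

**Compound list**

1 | (+)-cis-limonene 1,2-oxide, (1R,4R,6S)-1-methyl-4-(prop-1-en-2-yl)-7-oxabicyclo[4.1.0]heptane | CC(=C)[C@@H]1CC[C@@]2(C)O[C@H]2C1 | starting material
2 | 3-methyl-3-[(1S,3R,6R)-6-methyl-7-oxabicyclo[4.1.0]heptan-3-yl]-1,2,4-trioxolane (ozonide, epimers at the trioxolane carbon) | CC1(OOCO1)[C@@H]2CC[C@@]3(C)O[C@H]3C2 | intermediate
3 | 1-[(1S,3R,6R)-6-methyl-7-oxabicyclo[4.1.0]heptan-3-yl]ethan-1-one | CC(=O)[C@@H]1CC[C@@]2(C)O[C@H]2C1 | intermediate
4 | allylboronic acid pinacol ester | C=CCB1OC(C)(C)C(C)(C)O1 | starting material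
5 | pinacol borate ester of alcohol 6 | C=CC[C@@](C)(OB1OC(C)(C)C(C)(C)O1)[C@@H]2CC[C@@]3(C)O[C@H]3C2 | intermediate
6 | (2R)-2-[(1S,3R,6R)-6-methyl-7-oxabicyclo[4.1.0]heptan-3-yl]pent-4-en-2-ol | C=CC[C@@](C)(O)[C@@H]1CC[C@@]2(C)O[C@H]2C1 | intermediate
7 | 2-bromopropene | CC(Br)=C | starting material
8 | (2R)-5-(9-borabicyclo[3.3.1]nonan-9-yl)-2-[(1S,3R,6R)-6-methyl-7-oxabicyclo[4.1.0]heptan-3-yl]pentan-2-ol | C[C@@](O)(CCCB1C2CCCC1CCC2)[C@@H]3CC[C@@]4(C)O[C@H]4C3 | intermediate
9 | (2R)-6-methyl-2-[(1S,3R,6R)-6-methyl-7-oxabicyclo[4.1.0]heptan-3-yl]hept-6-en-2-ol | C=C(C)CCC[C@@](C)(O)[C@@H]1CC[C@@]2(C)O[C@H]2C1 | intermediate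
10 | (2R)-6-methyl-2-[(1S,3R,6R)-6-methyl-7-oxabicyclo[4.1.0]heptan-3-yl]hept-5-en-2-ol | CC(C)=CCC[C@@](C)(O)[C@@H]1CC[C@@]2(C)O[C@H]2C1 | intermediate
11 | (2R)-4-[(2S)-3,3-dimethyloxiran-2-yl]-2-[(1S,3R,6R)-6-methyl-7-oxabicyclo[4.1.0]heptan-3-yl]butan-2-ol | CC1(C)O[C@H]1CC[C@@](C)(O)[C@@H]2CC[C@@]3(C)O[C@H]3C2 | intermediate
12 | 2-[(2R,5R)-5-methyl-5-[(1S,3R,6R)-6-methyl-7-oxabicyclo[4.1.0]heptan-3-yl]oxolan-2-yl]propan-2-ol | CC(C)(O)[C@H]1CC[C@@](C)(O1)[C@@H]2CC[C@@]3(C)O[C@H]3C2 | intermediate
13 | 2-[(2R,5R)-5-[(1R,3S,4S)-4-bromo-4-methyl-3-(trimethylsilyloxy)cyclohexyl]-5-methyloxolan-2-yl]propan-2-ol | CC(C)(O)[C@H]1CC[C@@](C)(O1)[C@@H]2CC[C@](C)(Br)[C@@H](O[Si](C)(C)C)C2 | intermediate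
14 | 1-oxoniabicyclo[3.1.0]hexane (epoxonium) bromide formed from 13 by O-participation at C2 | CC1(C)[C@H]2CC[C@@](C)([O+]12)[C@@H]3CC[C@](C)(Br)[C@@H](O[Si](C)(C)C)C3.[Br-] | intermediate
15 | (2R,5R)-2-(2-bromopropan-2-yl)-5-[(1R,3S,4S)-4-bromo-4-methyl-3-(trimethylsilyloxy)cyclohexyl]-5-methyloxolane | CC(C)(Br)[C@H]1CC[C@@](C)(O1)[C@@H]2CC[C@](C)(Br)[C@@H](O[Si](C)(C)C)C2 | intermediate
16 | [(1S,2S,5R)-2-bromo-5-[(2R,5S)-5-bromo-2,6,6-trimethyloxan-2-yl]-2-methylcyclohexyl]oxy-trimethylsilane | CC1(C)O[C@@](C)([C@@H]2CC[C@](C)(Br)[C@@H](O[Si](C)(C)C)C2)CC[C@@H]1Br | intermediate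
17 | (1S,2S,5R)-2-bromo-5-[(2R,5S)-5-bromo-2,6,6-trimethyloxan-2-yl]-2-methylcyclohexan-1-ol | CC1(C)O[C@@](C)([C@@H]2CC[C@](C)(Br)[C@@H](O)C2)CC[C@@H]1Br | intermediate
18 | (1S,2S,5R)-2-bromo-5-[(2R,5S)-5-bromo-2,6,6-trimethyloxan-2-yl]-2-methylcyclohexyl trifluoromethanesulfonate | CC1(C)O[C@@](C)([C@@H]2CC[C@](C)(Br)[C@@H](OS(=O)(=O)C(F)(F)F)C2)CC[C@@H]1Br | intermediate
19 | β-face C3'/C4' bromonium ion (7-bromoniabicyclo[4.1.0]heptane) triflate | CC1(C)O[C@@](C)([C@@H]2CC[C@]3(C)[Br+][C@@H]3C2)CC[C@@H]1Br.[O-]S(=O)(=O)C(F)(F)F | intermediate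
20 | deoxycaespitol, (3S,6R)-3-bromo-6-[(1R,3R,4R)-3-bromo-4-chloro-4-methylcyclohexyl]-2,2,6-trimethyloxane | CC1(C)O[C@@](C)([C@@H]2CC[C@@](C)(Cl)[C@H](Br)C2)CC[C@@H]1Br | target

**Step count and risks**

Total step count: 8. Longest linear sequence: 8 steps (from 1).

Steps most likely to fail:

1. Step 7 (proposed new method). The oxonium ion may be opened mainly at the tertiary carbon without the tertiary bromide relaxing to the oxane. A 1,2-hydride shift from C3 to the cationic C2 (oxocarbenium formation) or cleavage of the tertiary ethers by HBr may also compete. The fallback uses known chemistry, sets out from 10 and comes back at 17. Treatment of 10 with 2,4,4,6-tetrabromocyclohexa-2,5-dienone in MeNO2/CH2Cl2 over K2CO3 should effect the known 6-endo (Markovnikov) bromoetherification of the tertiary bishomoallylic alcohol. It should give (3S,6R)-3-bromo-2,2,6-trimethyl-6-[(1S,3R,6R)-6-methyl-7-oxabicyclo[4.1.0]heptan-3-yl]oxane F1 together with its C3 epimer F2, because the remote C6 does not control the face of the bromonium ion; the two are separated by chromatography. F1 is then opened with TMSBr (1.1 equiv, CH2Cl2, −78 °C) to silyl ether 16, which the citric acid work-up converts to 17.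

2. Step 8 (proposed new method). Chloride may return to C3' through the chair-like trans-diaxial opening and give the regioisomeric chloro bromide, or the bromonium ion may lose a proton or Br+. The fallback uses known chemistry, sets out from 17 and comes back at 20. K2CO3 in MeOH should re-close the trans-diaxial bromohydrin to the epoxide F1 of the first fallback. Rhodium-carbenoid deoxygenation (dimethyl diazomalonate, Rh2(OAc)4 cat., toluene, 80 °C) should give (3S,6R)-3-bromo-2,2,6-trimethyl-6-[(1R)-4-methylcyclohex-3-en-1-yl]oxane F3. Direct Markovnikov anti bromochlorination of F3 (NBS, BnEt3NCl, CH2Cl2, −78 °C) should then give 20 together with the trans-diaxial adduct (3S,6R)-3-bromo-6-[(1R,3S,4S)-3-bromo-4-chloro-4-methylcyclohexyl]-2,2,6-trimethyloxane F4. F4 is expected to predominate, so this fallback trades selectivity for known chemistry and needs a separation.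

3. Step 2. The catalyst may show poor facial selectivity with a dialkyl ketone whose two groups differ only as methyl versus a secondary ring carbon. The fallback sets out from 3 and comes back at 10, so steps 3 and 4 are skipped. (4-Methylpent-3-en-1-yl)magnesium bromide F5, made from 5-bromo-2-methylpent-2-ene and magnesium, is added to 3 in THF at −78 °C. Without useful substrate control this should give 10 and its C6 epimer (2S)-6-methyl-2-[(1S,3R,6R)-6-methyl-7-oxabicyclo[4.1.0]heptan-3-yl]hept-5-en-2-ol F6, which are separated by chromatography.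

Further compounds
F1 | step 7 | (3S,6R)-3-bromo-2,2,6-trimethyl-6-[(1S,3R,6R)-6-methyl-7-oxabicyclo[4.1.0]heptan-3-yl]oxane | CC1(C)O[C@@](C)([C@@H]2CC[C@@]3(C)O[C@H]3C2)CC[C@@H]1Br
F2 | step 7 | (3R,6R)-3-bromo-2,2,6-trimethyl-6-[(1S,3R,6R)-6-methyl-7-oxabicyclo[4.1.0]heptan-3-yl]oxane | CC1(C)O[C@@](C)([C@@H]2CC[C@@]3(C)O[C@H]3C2)CC[C@H]1Br
F3 | step 8 | (3S,6R)-3-bromo-2,2,6-trimethyl-6-[(1R)-4-methylcyclohex-3-en-1-yl]oxane | CC1(C)O[C@@](C)([C@@H]2CCC(C)=CC2)CC[C@@H]1Br
F4 | step 8 | (3S,6R)-3-bromo-6-[(1R,3S,4S)-3-bromo-4-chloro-4-methylcyclohexyl]-2,2,6-trimethyloxane | CC1(C)O[C@@](C)([C@@H]2CC[C@](C)(Cl)[C@@H](Br)C2)CC[C@@H]1Br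
F5 | step 2 | (4-methylpent-3-en-1-yl)magnesium bromide | CC(C)=CCC[Mg]Br
F6 | step 2 | (2S)-6-methyl-2-[(1S,3R,6R)-6-methyl-7-oxabicyclo[4.1.0]heptan-3-yl]hept-5-en-2-ol | CC(C)=CCC[C@](C)(O)[C@@H]1CC[C@@]2(C)O[C@H]2C1
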